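**Plan**

1. Numbering used here: ring C1 (C=O), C2 (bears the side chain), C3 (=CH), C4 (CHMe), C5 (CHOH), C6 (CMe2); side chain C1' (CHOH), C2' (CHN); the fatty acid is numbered from its carboxyl carbon and its positions are written out in words (acid carbon 7 and so on).
2. Cuts: the amide bond between nitrogen and acid carbon 1 (made last); ring C2=C3 (ring-closing metathesis), then C1–C2 (Stille acylation), C4–C5 (crotylboration) and the C1'–acyl bond to D-serine (Weinreb ketone synthesis); in the acid the bonds between carbons 2 and 3 (Johnson–Claisen), 4 and 5 (vinyl Grignard), 6 and 7 (allylboration) and 12 and 13 (cross-metathesis).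
3. Forward: a C1/C3–C6 acid and a D-serine-derived vinylstannane (C2, C1', C2') are joined to an acyclic dienone, the only ring is then closed, and the separately made fatty acid is put on nitrogen before final desilylation.
4. Enabling feature: C2 is both the α-carbon of the enone and the bearer of carbinol C1' (a Morita–Baylis–Hillman pattern), C2=C3 is the only C=C of the ring, and C6 is quaternary. An α-methylene ketone with a vinyl group on C4 is therefore a non-enolisable diene that the gem-dimethyl group predisposes to close at C2=C3.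
5. Stereochemistry: C2' is bought (Boc-D-Ser(Me)-OH) and C1' is relayed from it by chelation-controlled reduction; C4 and C5 are set together in one (Z)-crotylboration; the methyl-bearing acid carbon 9 is bought ((S)-citronellal), the methoxy-bearing acid carbon 7 comes from an allylboration, and the (E)-alkene between acid carbons 4 and 5 from the chair Claisen transition state.

Key step: step 11

Remark on the chemistry: mixtures at elements that are destroyed later (alkene geometry after the cross-metathesis, the carbinol made by vinyl addition) are carried on unseparated; the chiral starting materials are taken as commercial single enantiomers.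

**Part A – ring carbons C1, C3–C6**

Step 1
Reactants: 1 methyl 3-hydroxy-2,2-dimethylpropanoate
Product: 2 methyl 2,2-dimethyl-3-oxopropanoate
Conditions: TEMPO (cat.), PhI(OAc)2, CH2Cl2, rt
Reagents that add atoms: none
Why: Nitroxyl-catalysed alcohol oxidation should stop at the non-enolisable neopentyl aldehyde and leave the ester untouched.

Step 2
Reactants: 2 methyl 2,2-dimethyl-3-oxopropanoate
Product: 4 methyl (3R,4S)-3-hydroxy-2,2,4-trimethylhex-5-enoate, via borinate ester 3 (not isolated)
Conditions: cis-2-butene, n-BuLi, KOtBu, THF, −78 to −45 °C; (+)-Ipc2BOMe [(−)-α-pinene series], −78 °C; BF3·OEt2; 2, −78 °C; then 3 M NaOH, 30% H2O2, 0 °C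
Reagents that add atoms: cis-2-butene (C/C=C\C)
Why: Brown (Z)-crotylboration through a closed chair transition state, in which the Z geometry fixes the syn relation of C3–OH and C4–CH3 and the (+)-isopinocampheyl ligands direct attack to the Re face of the aldehyde, should set both centres (ring C5 and C4) in one event; the brief cold peroxide work-up should spare the hindered ester.

Step 3
Reactants: 4 methyl (3R,4S)-3-hydroxy-2,2,4-trimethylhex-5-enoate
Product: 5 methyl (3R,4S)-3-((tert-butyldimethylsilyl)oxy)-2,2,4-trimethylhex-5-enoate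
Conditions: TBSOTf, 2,6-lutidine, CH2Cl2, 0 °C
Reagents that add atoms: tert-butyldimethylsilyl trifluoromethanesulfonate (CC(C)(C)[Si](C)(C)OS(=O)(=O)C(F)(F)F)
Why: Silyl ether formation with the reactive silyl triflate should protect the hindered secondary alcohol with a group that survives base, palladium, ruthenium and brief acid.

Step 4
Reactants: 5 methyl (3R,4S)-3-((tert-butyldimethylsilyl)oxy)-2,2,4-trimethylhex-5-enoate
Product: 6 (3R,4S)-3-((tert-butyldimethylsilyl)oxy)-2,2,4-trimethylhex-5-enoic acid
Conditions: LiOH·H2O, THF/MeOH/H2O, 60 °C; then 1 M HCl to pH 3, 0 °C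
Reagents that add atoms: lithium hydroxide ([Li+].[OH-])
Why: Saponification of the hindered methyl ester should be clean because the α-carbon is quaternary and the β-oxygen is silylated, so neither epimerisation nor retro-aldol cleavage is possible.

**Part B – C2, C1', C2' and ring closure**

Step 5
Reactants: 7 (R)-2-((tert-butoxycarbonyl)amino)-3-methoxypropanoic acid
Product: 8 tert-butyl (R)-(3-methoxy-1-(methoxy(methyl)amino)-1-oxopropan-2-yl)carbamate
Conditions: MeNHOMe·HCl, EDC·HCl, HOBt (cat.), N-methylmorpholine, CH2Cl2, 0 °C to rt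
Reagents that add atoms: N,O-dimethylhydroxylamine hydrochloride (CNOC.Cl)
Why: Carbodiimide amidation to the Weinreb amide should keep the α-centre because urethane N-protection suppresses oxazolone formation.

Step 6
Reactants: 8 tert-butyl (R)-(3-methoxy-1-(methoxy(methyl)amino)-1-oxopropan-2-yl)carbamate
Product: 9 tert-butyl (R)-(1-methoxy-3-oxopent-4-yn-2-yl)carbamate
Conditions: HC≡CMgBr (3.5 equiv), THF, −78 to 0 °C; inverse quench into cold 1 M HCl
Reagents that add atoms: ethynylmagnesium bromide (C#C[Mg]Br)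
Why: Weinreb ketone synthesis, in which the first equivalent of Grignard reagent deprotonates the carbamate N–H (shielding the α-hydrogen from enolisation and β-elimination of methoxide), the second adds once to give the stable chelate, and the acidic quench keeps the released amine protonated so that it cannot add to the ynone.

Step 7
Reactants: 9 tert-butyl (R)-(1-methoxy-3-oxopent-4-yn-2-yl)carbamate
Product: 10 tert-butyl ((2R,3S)-3-hydroxy-1-methoxypent-4-yn-2-yl)carbamate
Conditions: LiAlH(OtBu)3, EtOH, −78 °C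
Reagents that add atoms: none
Why: Diastereoselective 1,2-reduction of a carbamate-protected α-amino ketone, in which hydride delivery to the N–H/C=O chelated (Cram cyclic) arrangement from the side of the small α-hydrogen is expected to give the anti amino alcohol, so the new C1' centre (3S) is relayed from C2'.

Step 8
Reactants: 10 tert-butyl ((2R,3S)-3-hydroxy-1-methoxypent-4-yn-2-yl)carbamate
Product: 11 tert-butyl ((2R,3S)-3-((tert-butyldimethylsilyl)oxy)-1-methoxypent-4-yn-2-yl)carbamate
Conditions: TBSCl, imidazole, DMF, rt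
Reagents that add atoms: tert-butyldimethylsilyl chloride (CC(C)(C)[Si](C)(C)Cl)
Why: Imidazole-mediated silyl ether formation should protect the propargylic alcohol under conditions that do not touch the Boc carbamate.

Step 9
Reactants: 11 tert-butyl ((2R,3S)-3-((tert-butyldimethylsilyl)oxy)-1-methoxypent-4-yn-2-yl)carbamate
Product: 12 tert-butyl ((2R,3R)-3-((tert-butyldimethylsilyl)oxy)-1-methoxy-4-(tributylstannyl)pent-4-en-2-yl)carbamate
Conditions: Bu3SnH, Mo(CO)3(CNtBu)3 (cat.), hydroquinone (cat.), THF, 55 °C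
Reagents that add atoms: tributyltin hydride (CCCC[SnH](CCCC)CCCC)
Why: Molybdenum-catalysed hydrostannation of a terminal alkyne with a propargylic oxygen substituent, for which the zerovalent molybdenum isonitrile complex is expected to place tin on the internal carbon and give the 1,1-disubstituted vinylstannane, hydroquinone suppressing the radical pathway to the linear isomer.

Step 10
Reactants: 6 (3R,4S)-3-((tert-butyldimethylsilyl)oxy)-2,2,4-trimethylhex-5-enoic acid; 12 tert-butyl ((2R,3R)-3-((tert-butyldimethylsilyl)oxy)-1-methoxy-4-(tributylstannyl)pent-4-en-2-yl)carbamate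
Product: 14 tert-butyl ((2R,3S,7R,8S)-3,7-bis((tert-butyldimethylsilyl)oxy)-1-methoxy-6,6,8-trimethyl-4-methylidene-5-oxodec-9-en-2-yl)carbamate, via acid chloride 13 (not isolated)
Conditions: 6, 1-chloro-N,N,2-trimethylprop-1-en-1-amine, CH2Cl2, 0 °C to rt; then 12, Pd2(dba)3 (cat.), P(2-furyl)3, CuI (cat.), toluene, 60 °C
Reagents that add atoms: none
Why: Stille acylation (ketone synthesis), in which the acid chloride is formed under neutral conditions and can neither form a ketene nor epimerise (quaternary α-carbon), and copper-assisted transfer of the vinyl group from tin to the acyl palladium species should form the C1–C2 bond and give the Morita–Baylis–Hillman-type dienone.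

Step 11
Reactants: 14 tert-butyl ((2R,3S,7R,8S)-3,7-bis((tert-butyldimethylsilyl)oxy)-1-methoxy-6,6,8-trimethyl-4-methylidene-5-oxodec-9-en-2-yl)carbamate
Product: 15 tert-butyl ((1S,2R)-1-((tert-butyldimethylsilyl)oxy)-1-((3S,4R)-4-((tert-butyldimethylsilyl)oxy)-3,5,5-trimethyl-6-oxocyclohex-1-en-1-yl)-3-methoxypropan-2-yl)carbamate
Conditions: Hoveyda–Grubbs second-generation catalyst (10 mol%), 1,4-benzoquinone (cat.), toluene (0.005 M), 80 °C, argon sparge
Reagents that add atoms: none
Why: The ruthenium alkylidene should initiate at the monosubstituted vinyl group on C4, the only unhindered alkene, and then undergo [2+2] cycloaddition and cycloreversion with the 1,1-disubstituted α-methylene ketone alkene, releasing ethylene. The closest known reaction type is ring-closing metathesis of α-methylene ketone dienes (Morita–Baylis–Hillman-type adducts) to 2-substituted cycloalk-2-enones with second-generation ruthenium carbenes. The six-membered carbocycle is closed by ring-closing olefin metathesis at C2=C3, the Z geometry of the new trisubstituted alkene being enforced by the ring. No new stereocentre is formed, and the four existing centres are not at risk because the conditions are neutral, the ketone has no α-hydrogen, and benzoquinone intercepts ruthenium hydrides that could move the C2=C3 bond towards C4. The step needs ring closure to win over intermolecular cross-metathesis at the vinyl group, which high dilution, the gem-dimethyl group at C6 (Thorpe–Ingold effect) and the presence of only two alkenes in the substrate should secure. Loss of ethylene drives the reaction, and the conjugated trisubstituted alkene of the product should be inert to further metathesis.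

Step 12
Reactants: 15 tert-butyl ((1S,2R)-1-((tert-butyldimethylsilyl)oxy)-1-((3S,4R)-4-((tert-butyldimethylsilyl)oxy)-3,5,5-trimethyl-6-oxocyclohex-1-en-1-yl)-3-methoxypropan-2-yl)carbamate
Product: 16 (4S,5R)-2-((1S,2R)-2-amino-1-((tert-butyldimethylsilyl)oxy)-3-methoxypropyl)-5-((tert-butyldimethylsilyl)oxy)-4,6,6-trimethylcyclohex-2-en-1-one
Conditions: TFA/CH2Cl2 (1:4), 0 °C; then sat. aq. NaHCO3
Reagents that add atoms: none
Why: Acidolysis of the Boc carbamate (loss of the tert-butyl cation, then decarboxylation) should spare the secondary silyl ethers in the cold, and the free amine is carried into step 21 at once so that it has no time to condense with the hindered ketone or add to the enone.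

**Part C – fatty acid**

Step 13
Reactants: 17 (S)-citronellal
Product: 18 (S)-3-methyldec-6-enal (E/Z mixture)
Conditions: 1-pentene (excess), Hoveyda–Grubbs second-generation catalyst (cat.), CH2Cl2, 40 °C (sealed tube)
Reagents that add atoms: 1-pentene (C=CCCC)
Why: Olefin cross-metathesis of the trisubstituted prenyl-type alkene with a terminal alkene is driven by loss of 2-methylpropene, does not touch the remote stereocentre, and its alkene geometry is irrelevant because of step 14.

Step 14
Reactants: 18 (S)-3-methyldec-6-enal (E/Z mixture)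
Product: 19 (S)-3-methyldecanal
Conditions: H2 (1 atm), Pd/C, EtOAc, rt
Reagents that add atoms: none
Why: Heterogeneous catalytic hydrogenation of the isolated C=C bond should be much faster than reduction of the aliphatic aldehyde under neutral conditions.

Step 15
Reactants: 19 (S)-3-methyldecanal
Product: 21 (4S,6S)-6-methyltridec-1-en-4-ol, via borinate ester 20 (not isolated)
Conditions: (−)-Ipc2B(allyl) [(+)-α-pinene series], Et2O, −78 °C; then 3 M NaOH, 30% H2O2, 0 °C to rt
Reagents that add atoms: (−)-B-allyldiisopinocampheylborane (C=CCB([C@@H]1C[C@@H]2C[C@H]([C@H]1C)C2(C)C)[C@@H]1C[C@@H]2C[C@H]([C@H]1C)C2(C)C)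
Why: Brown allylboration through a chair transition state, in which the (−)-isopinocampheyl ligands direct the allyl group to the Si face of the aldehyde under reagent control (the β-methyl centre having little influence), should set the carbinol that becomes the methoxy-bearing carbon 7 of the acid.

Step 16
Reactants: 21 (4S,6S)-6-methyltridec-1-en-4-ol
Product: 22 (4S,6S)-4-methoxy-6-methyltridec-1-ene
Conditions: NaH, MeI, THF, 0 °C to rt
Reagents that add atoms: iodomethane (CI)
Why: Williamson etherification of the secondary alkoxide with methyl iodide proceeds at oxygen and leaves the carbinol configuration unchanged.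

Step 17
Reactants: 22 (4S,6S)-4-methoxy-6-methyltridec-1-ene
Product: 24 (3R,5S)-3-methoxy-5-methyldodecanal, via ozonide 23 (not isolated)
Conditions: O3, CH2Cl2, −78 °C; then PPh3, −78 °C to rt
Reagents that add atoms: ozone ([O-][O+]=O)
Why: Ozonolysis with reductive work-up cleaves the only alkene to the β-methoxy aldehyde, which is used crude to avoid β-elimination of methanol.

Step 18
Reactants: 24 (3R,5S)-3-methoxy-5-methyldodecanal
Product: 25 (5R,7S)-5-methoxy-7-methyltetradec-1-en-3-ol (C3 epimers)
Conditions: CH2=CHMgBr, THF, −78 °C; then sat. aq. NH4Cl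
Reagents that add atoms: vinylmagnesium bromide (C=C[Mg]Br)
Why: Grignard addition to the aldehyde gives the allylic alcohol, whose new carbinol configuration does not matter because both epimers converge in step 19.

Step 19
Reactants: 25 (5R,7S)-5-methoxy-7-methyltetradec-1-en-3-ol (C3 epimers)
Product: 27 ethyl (4E,7R,9S)-7-methoxy-9-methylhexadec-4-enoate, via ketene acetal 26 (not isolated)
Conditions: MeC(OEt)3 (excess), EtCO2H (cat.), 140 °C, distillation of EtOH
Reagents that add atoms: triethyl orthoacetate (CCOC(C)(OCC)OCC)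
Why: Johnson–Claisen rearrangement of the ketene acetal through a chair transition state with the alkyl chain equatorial should give the (E)-alkene and removes the carbinol centre.

Step 20
Reactants: 27 ethyl (4E,7R,9S)-7-methoxy-9-methylhexadec-4-enoate
Product: 28 (4E,7R,9S)-7-methoxy-9-methylhexadec-4-enoic acid
Conditions: LiOH·H2O, THF/MeOH/H2O, rt; then 1 M HCl to pH 3
Reagents that add atoms: lithium hydroxide ([Li+].[OH-])
Why: Saponification of the unhindered ethyl ester is mild enough to leave the methyl ether and the (E)-alkene untouched.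

**Endgame**

Step 21
Reactants: 16 (4S,5R)-2-((1S,2R)-2-amino-1-((tert-butyldimethylsilyl)oxy)-3-methoxypropyl)-5-((tert-butyldimethylsilyl)oxy)-4,6,6-trimethylcyclohex-2-en-1-one; 28 (4E,7R,9S)-7-methoxy-9-methylhexadec-4-enoic acid
Product: 29 (4E,7R,9S)-N-((1S,2R)-1-((tert-butyldimethylsilyl)oxy)-1-((3S,4R)-4-((tert-butyldimethylsilyl)oxy)-3,5,5-trimethyl-6-oxocyclohex-1-en-1-yl)-3-methoxypropan-2-yl)-7-methoxy-9-methylhexadec-4-enamide
Conditions: EDC·HCl, HOBt, iPr2NEt, CH2Cl2, 0 °C to rt
Reagents that add atoms: none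
Why: Carbodiimide/HOBt amide coupling should be clean because the acid has no α-stereocentre and the primary amine is the only free nucleophile.

Step 22
Reactants: 29 (4E,7R,9S)-N-((1S,2R)-1-((tert-butyldimethylsilyl)oxy)-1-((3S,4R)-4-((tert-butyldimethylsilyl)oxy)-3,5,5-trimethyl-6-oxocyclohex-1-en-1-yl)-3-methoxypropan-2-yl)-7-methoxy-9-methylhexadec-4-enamide
Product: 30 (4E,7R,9S)-N-((1S,2R)-1-hydroxy-1-((3S,4R)-4-hydroxy-3,5,5-trimethyl-6-oxocyclohex-1-en-1-yl)-3-methoxypropan-2-yl)-7-methoxy-9-methylhexadec-4-enamide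
Conditions: HF·pyridine, pyridine/THF, 0 °C to rt
Reagents that add atoms: none
Why: Fluoride-mediated desilylation under buffered acidic conditions is chosen over basic fluoride because the β-hydroxy ketone with a quaternary α-carbon could undergo retro-aldol cleavage under base.

**Compound list**

1 | methyl 3-hydroxy-2,2-dimethylpropanoate | COC(=O)C(C)(C)CO | starting material
2 | methyl 2,2-dimethyl-3-oxopropanoate | COC(=O)C(C)(C)C=O | intermediate
3 | methyl (3R,4S)-3-((di((+)-isopinocampheyl)boranyl)oxy)-2,2,4-trimethylhex-5-enoate | C=C[C@H](C)[C@@H](OB([C@H]1C[C@H]2C[C@@H]([C@@H]1C)C2(C)C)[C@H]1C[C@H]2C[C@@H]([C@@H]1C)C2(C)C)C(C)(C)C(=O)OC | intermediate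
4 | methyl (3R,4S)-3-hydroxy-2,2,4-trimethylhex-5-enoate | C=C[C@H](C)[C@@H](O)C(C)(C)C(=O)OC | intermediate
5 | methyl (3R,4S)-3-((tert-butyldimethylsilyl)oxy)-2,2,4-trimethylhex-5-enoate | C=C[C@H](C)[C@@H](O[Si](C)(C)C(C)(C)C)C(C)(C)C(=O)OC | intermediate
6 | (3R,4S)-3-((tert-butyldimethylsilyl)oxy)-2,2,4-trimethylhex-5-enoic acid | C=C[C@H](C)[C@@H](O[Si](C)(C)C(C)(C)C)C(C)(C)C(=O)O | intermediate
7 | (R)-2-((tert-butoxycarbonyl)amino)-3-methoxypropanoic acid (Boc-D-Ser(Me)-OH) | CC(C)(C)OC(=O)N[C@H](COC)C(=O)O | starting material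
8 | tert-butyl (R)-(3-methoxy-1-(methoxy(methyl)amino)-1-oxopropan-2-yl)carbamate | CC(C)(C)OC(=O)N[C@H](COC)C(=O)N(C)OC | intermediate
9 | tert-butyl (R)-(1-methoxy-3-oxopent-4-yn-2-yl)carbamate | CC(C)(C)OC(=O)N[C@H](COC)C(=O)C#C | intermediate
10 | tert-butyl ((2R,3S)-3-hydroxy-1-methoxypent-4-yn-2-yl)carbamate | CC(C)(C)OC(=O)N[C@H](COC)[C@@H](O)C#C | intermediate
11 | tert-butyl ((2R,3S)-3-((tert-butyldimethylsilyl)oxy)-1-methoxypent-4-yn-2-yl)carbamate | CC(C)(C)OC(=O)N[C@H](COC)[C@@H](O[Si](C)(C)C(C)(C)C)C#C | intermediate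
12 | tert-butyl ((2R,3R)-3-((tert-butyldimethylsilyl)oxy)-1-methoxy-4-(tributylstannyl)pent-4-en-2-yl)carbamate | CC(C)(C)OC(=O)N[C@H](COC)[C@@H](O[Si](C)(C)C(C)(C)C)C(=C)[Sn](CCCC)(CCCC)CCCC | intermediate
13 | (3R,4S)-3-((tert-butyldimethylsilyl)oxy)-2,2,4-trimethylhex-5-enoyl chloride | C=C[C@H](C)[C@@H](O[Si](C)(C)C(C)(C)C)C(C)(C)C(=O)Cl | intermediate
14 | tert-butyl ((2R,3S,7R,8S)-3,7-bis((tert-butyldimethylsilyl)oxy)-1-methoxy-6,6,8-trimethyl-4-methylidene-5-oxodec-9-en-2-yl)carbamate | CC(C)(C)OC(=O)N[C@H](COC)[C@@H](O[Si](C)(C)C(C)(C)C)C(=C)C(=O)C(C)(C)[C@H](O[Si](C)(C)C(C)(C)C)[C@@H](C)C=C | intermediate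
15 | tert-butyl ((1S,2R)-1-((tert-butyldimethylsilyl)oxy)-1-((3S,4R)-4-((tert-butyldimethylsilyl)oxy)-3,5,5-trimethyl-6-oxocyclohex-1-en-1-yl)-3-methoxypropan-2-yl)carbamate | CC(C)(C)OC(=O)N[C@H](COC)[C@@H](O[Si](C)(C)C(C)(C)C)C1=C[C@H](C)[C@@H](O[Si](C)(C)C(C)(C)C)C(C)(C)C1=O | intermediate
16 | (4S,5R)-2-((1S,2R)-2-amino-1-((tert-butyldimethylsilyl)oxy)-3-methoxypropyl)-5-((tert-butyldimethylsilyl)oxy)-4,6,6-trimethylcyclohex-2-en-1-one | N[C@H](COC)[C@@H](O[Si](C)(C)C(C)(C)C)C1=C[C@H](C)[C@@H](O[Si](C)(C)C(C)(C)C)C(C)(C)C1=O | intermediate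
17 | (S)-citronellal ((S)-3,7-dimethyloct-6-enal) | CC(C)=CCC[C@H](C)CC=O | starting material
18 | (S)-3-methyldec-6-enal (E/Z mixture) | CCCC=CCC[C@H](C)CC=O | intermediate
19 | (S)-3-methyldecanal | CCCCCCC[C@H](C)CC=O | intermediate
20 | (4S,6S)-6-methyltridec-1-en-4-yl di((−)-isopinocampheyl)borinate | CCCCCCC[C@H](C)C[C@H](CC=C)OB([C@@H]1C[C@@H]2C[C@H]([C@H]1C)C2(C)C)[C@@H]1C[C@@H]2C[C@H]([C@H]1C)C2(C)C | intermediate
21 | (4S,6S)-6-methyltridec-1-en-4-ol | CCCCCCC[C@H](C)C[C@H](CC=C)O | intermediate
22 | (4S,6S)-4-methoxy-6-methyltridec-1-ene | CCCCCCC[C@H](C)C[C@H](CC=C)OC | intermediate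
23 | 3-((2R,4S)-2-methoxy-4-methylundecyl)-1,2,4-trioxolane (epimers at the ring carbon) | CCCCCCC[C@H](C)C[C@H](CC1OCOO1)OC | intermediate
24 | (3R,5S)-3-methoxy-5-methyldodecanal | CCCCCCC[C@H](C)C[C@H](CC=O)OC | intermediate
25 | (5R,7S)-5-methoxy-7-methyltetradec-1-en-3-ol (C3 epimers) | CCCCCCC[C@H](C)C[C@H](CC(O)C=C)OC | intermediate
26 | (5R,7S)-3-((1-ethoxyvinyl)oxy)-5-methoxy-7-methyltetradec-1-ene (C3 epimers) | CCCCCCC[C@H](C)C[C@H](CC(OC(=C)OCC)C=C)OC | intermediate
27 | ethyl (4E,7R,9S)-7-methoxy-9-methylhexadec-4-enoate | CCCCCCC[C@H](C)C[C@H](C/C=C/CCC(=O)OCC)OC | intermediate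
28 | (4E,7R,9S)-7-methoxy-9-methylhexadec-4-enoic acid | CCCCCCC[C@H](C)C[C@H](C/C=C/CCC(=O)O)OC | intermediate
29 | (4E,7R,9S)-N-((1S,2R)-1-((tert-butyldimethylsilyl)oxy)-1-((3S,4R)-4-((tert-butyldimethylsilyl)oxy)-3,5,5-trimethyl-6-oxocyclohex-1-en-1-yl)-3-methoxypropan-2-yl)-7-methoxy-9-methylhexadec-4-enamide | CCCCCCC[C@H](C)C[C@H](C/C=C/CCC(=O)N[C@H](COC)[C@@H](O[Si](C)(C)C(C)(C)C)C1=C[C@H](C)[C@@H](O[Si](C)(C)C(C)(C)C)C(C)(C)C1=O)OC | intermediate
30 | (4E,7R,9S)-N-((1S,2R)-1-hydroxy-1-((3S,4R)-4-hydroxy-3,5,5-trimethyl-6-oxocyclohex-1-en-1-yl)-3-methoxypropan-2-yl)-7-methoxy-9-methylhexadec-4-enamide | CCCCCCC[C@H](C)C[C@H](C/C=C/CCC(=O)N[C@H](COC)[C@@H](O)C1=C[C@H](C)[C@@H](O)C(C)(C)C1=O)OC | target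

**Step count and risks**

Total step count: 22. Longest linear sequence: 10 steps (steps 5–12, 21 and 22 from 7; equally steps 13–22 from 17).

Steps most likely to fail:

Step 10 (Stille acylation). Transmetallation of the hindered 1-substituted vinylstannane to the hindered acyl palladium species may be slow, so that protodestannylation, homocoupling or decarbonylation takes over. The fallback sets out from 12 and 5 and comes back at 14. Iododestannylation of 12 (I2, CH2Cl2, 0 °C) should give the vinyl iodide tert-butyl ((2R,3R)-3-((tert-butyldimethylsilyl)oxy)-4-iodo-1-methoxypent-4-en-2-yl)carbamate F1. Ester 5 is reduced with i-Bu2AlH to (3R,4S)-3-((tert-butyldimethylsilyl)oxy)-2,2,4-trimethylhex-5-en-1-ol F2 and oxidised with Dess–Martin periodinane to (3R,4S)-3-((tert-butyldimethylsilyl)oxy)-2,2,4-trimethylhex-5-enal F3. Nozaki–Hiyama–Kishi coupling of the two (CrCl2, NiCl2 cat., DMSO) should give the dienol tert-butyl ((2R,3S,7R,8S)-3,7-bis((tert-butyldimethylsilyl)oxy)-5-hydroxy-1-methoxy-6,6,8-trimethyl-4-methylidenedec-9-en-2-yl)carbamate F4 as a mixture of C5 epimers, and Dess–Martin oxidation returns dienone 14.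

Step 11 (ring-closing metathesis). Metathesis at the electron-poor, hindered 1,1-disubstituted enone alkene may be sluggish, so that intermolecular dimerisation at the vinyl group competes. The fallback sets out from 14 and comes back at 15, and moves the ring closure to the alcohol oxidation level. Luche reduction of 14 (NaBH4, CeCl3·7H2O, MeOH, −78 °C) should give the same dienol tert-butyl ((2R,3S,7R,8S)-3,7-bis((tert-butyldimethylsilyl)oxy)-5-hydroxy-1-methoxy-6,6,8-trimethyl-4-methylidenedec-9-en-2-yl)carbamate F4, whose allylic-alcohol alkene is a better metathesis partner. Ring-closing metathesis with the same ruthenium catalyst should give the cyclohexenol tert-butyl ((1S,2R)-1-((tert-butyldimethylsilyl)oxy)-1-((3S,4R)-4-((tert-butyldimethylsilyl)oxy)-6-hydroxy-3,5,5-trimethylcyclohex-1-en-1-yl)-3-methoxypropan-2-yl)carbamate F5 (C6 epimers), and allylic oxidation (Dess–Martin periodinane or MnO2) gives 15.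

Step 7 (ynone reduction). Facial selectivity of hydride delivery to the terminal ynone may be poor, or conjugate addition to the ynone may compete. The fallback sets out from 8 and comes back at 10, and replaces substrate control by catalyst control on a more robust silyl ynone. Addition of lithium (trimethylsilyl)acetylide to 8 should give tert-butyl (R)-(1-methoxy-3-oxo-5-(trimethylsilyl)pent-4-yn-2-yl)carbamate F6. Noyori transfer hydrogenation with RuCl[(R,R)-TsDPEN](p-cymene) in iPrOH should give tert-butyl ((2R,3S)-3-hydroxy-1-methoxy-5-(trimethylsilyl)pent-4-yn-2-yl)carbamate F7, and K2CO3 in MeOH removes the silyl group to give 10.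

Further compounds
F1 | step 10 | tert-butyl ((2R,3R)-3-((tert-butyldimethylsilyl)oxy)-4-iodo-1-methoxypent-4-en-2-yl)carbamate | CC(C)(C)OC(=O)N[C@H](COC)[C@@H](O[Si](C)(C)C(C)(C)C)C(I)=C
F2 | step 10 | (3R,4S)-3-((tert-butyldimethylsilyl)oxy)-2,2,4-trimethylhex-5-en-1-ol | C=C[C@H](C)[C@@H](O[Si](C)(C)C(C)(C)C)C(C)(C)CO
F3 | step 10 | (3R,4S)-3-((tert-butyldimethylsilyl)oxy)-2,2,4-trimethylhex-5-enal | C=C[C@H](C)[C@@H](O[Si](C)(C)C(C)(C)C)C(C)(C)C=O
F4 | step 10 | tert-butyl ((2R,3S,7R,8S)-3,7-bis((tert-butyldimethylsilyl)oxy)-5-hydroxy-1-methoxy-6,6,8-trimethyl-4-methylidenedec-9-en-2-yl)carbamate (C5 epimers) | CC(C)(C)OC(=O)N[C@H](COC)[C@@H](O[Si](C)(C)C(C)(C)C)C(=C)C(O)C(C)(C)[C@H](O[Si](C)(C)C(C)(C)C)[C@@H](C)C=C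
F5 | step 11 | tert-butyl ((1S,2R)-1-((tert-butyldimethylsilyl)oxy)-1-((3S,4R)-4-((tert-butyldimethylsilyl)oxy)-6-hydroxy-3,5,5-trimethylcyclohex-1-en-1-yl)-3-methoxypropan-2-yl)carbamate (C6 epimers) | CC(C)(C)OC(=O)N[C@H](COC)[C@@H](O[Si](C)(C)C(C)(C)C)C1=C[C@H](C)[C@@H](O[Si](C)(C)C(C)(C)C)C(C)(C)C1O
F6 | step 7 | tert-butyl (R)-(1-methoxy-3-oxo-5-(trimethylsilyl)pent-4-yn-2-yl)carbamate | CC(C)(C)OC(=O)N[C@H](COC)C(=O)C#C[Si](C)(C)C
F7 | step 7 | tert-butyl ((2R,3S)-3-hydroxy-1-methoxy-5-(trimethylsilyl)pent-4-yn-2-yl)carbamate | CC(C)(C)OC(=O)N[C@H](COC)[C@@H](O)C#C[Si](C)(C)C
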